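Compare the two earlier runs at the same time and the same starting complex: at 50.0 min green holds 3.94 times blue's complex with two exchanged, on 3.56 times its incoming ligand.

| setting | blue | green | Thursday's | Sunday's |
|---|---|---|---|---|
| starting complex | 0.80 M | 0.80 M | 0.80 M | 0.80 M |
| incoming ligand | 0.73 equiv | 2.6 equiv | 2.00 equiv | 0.500 equiv |
| remark | run made earlier | run made earlier |  |  |
| time |  |  | 2.0 h | 2.0 h |

| run | time / min | complex with two exchanged / % |
|---|---|---|
| blue | 3.00 | 0 |
| blue | 10.0 | 0 |
| blue | 15.0 | 0 |
| blue | 25.0 | 1.1 |
| blue | 40.0 | 2.6 |
| blue | 50.0 | 3.4 |
| blue | 60.0 | 2.4 |
| green | 8.00 | 2.3 |
| green | 15.0 | 5.0 |
| green | 25.0 | 8.1 |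
| green | 30.0 | 9.6 |
| green | 40.0 | 12.5 |
| green | 50.0 | 13.4 |
| green | 60.0 | 13.6 |

(readings scatter by 0.5 percentage points)

- reactions considered so far: starting complex + incoming ligand -> leaving ligand + complex with one exchanged; leaving ligand + complex with two exchanged -> side product; complex with one exchanged + incoming ligand -> leaving ligand + complex with two exchanged; complex with two exchanged + incoming ligand -> leaving ligand + complex with three exchanged; complex with two exchanged -> over-reaction product

* which of these holds the largest part of the starting complex at the end of Thursday's (complex with three exchanged / starting complex / complex with one exchanged / complex with two exchanged)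
* which of these holds the largest part of the starting complex at the end of Sunday's (complex with three exchanged / starting complex / complex with one exchanged / complex with two exchanged)
* final complex with two exchanged in Thursday's, as a percentage of the starting complex charged

That suggests a bench rule: late in a run, the complex with two exchanged goes with the charge of incoming ligand. Green's last reading over green's charge gives 5.23%. This is the plateau share, the percentage of the charged starting complex standing as complex with two exchanged per equivalent of incoming ligand. For Thursday's it gives 10.5%.

Now go round once more and put the rule back on blue: the share came from green, but blue's reading at 50.0 min suggested the rule, so this is no independent check. It gives 3.82% against the 3.4% read at 50.0 min, a gap of 0.42 percentage points with a scatter of 0.5 points. But blue's last reading is down at 2.4%, so the level may not hold. That is the border of the rule: it lasts as long as the plateau does, and Thursday's asked time is twice green's last reading, beyond what the runs cover.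

I still commit to 10.5%. The runs report the complex with two exchanged and none of the other forms, so I make no ranking of my own for Thursday's. In Sunday's, incoming ligand is the limiting reagent at 0.500 equiv, so at least half stays as starting complex.

The forecast gives 11%, complex with one exchanged and starting complex by a reckoning of its own, concluding that “the bulk stays as the one-exchanged complex”.

Thursday's gives 11.4%, with complex with one exchanged largest at 34.9%. Sunday's gives starting complex at 69.7%.

    starting complex + incoming ligand → leaving ligand + complex with one exchanged (k = 2.20 × 10⁻⁴ /M/s)
    leaving ligand + complex with two exchanged → side product (k = 3.40 × 10⁻⁵ /M/s)
    complex with one exchanged + incoming ligand → leaving ligand + complex with two exchanged (k = 2.10 × 10⁻⁴ /M/s)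
    complex with two exchanged + incoming ligand → leaving ligand + complex with three exchanged (k = 2.90 × 10⁻⁴ /M/s)
    complex with two exchanged → over-reaction product (k = 2.10 × 10⁻⁴ /s)

Take a neighbouring flask like Thursday's but with 1.20 equiv of incoming ligand. The plateau share gives 6.28% of complex with two exchanged, and the flask stands at 7.60%. That reckoning is lower than the flask, as 10.5% was lower than Thursday's 11.4%. In this neighbour the largest part is no longer the complex with one exchanged: starting complex holds it, at 41.8%.

(Readings and results come from a simulation with made-up constants, noise included.)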